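In its first 1.00 min the south-west flask, at 110 °C, makes target at 0.210 min⁻¹, in fractions of the charge. The readings then cross 36.0%, the midpoint of the last reading, between 2.00 min and 3.00 min. I interpolate 2.13 min, and I call this the rise half-life, the time that halves the gap between the target and its level.

the same everywhere: starting material 1.7 M

| run | temperature | remark | time |
|---|---|---|---|
| south-west | 110 °C | the very flask that is asked about, followed so far |  |
| south-east | 105 °C | run made earlier |  |
| flask | 110 °C |  | 20 min |

| run | time / min | target / % |
|---|---|---|
| south-west | 1.00 | 21 |
| south-west | 2.00 | 34 |
| south-west | 3.00 | 49 |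
| south-west | 6.00 | 65 |
| south-west | 12.0 | 72 |
| south-east | 1.00 | 13 |
| south-east | 2.00 | 30 |
| south-east | 3.00 | 35 |
| south-east | 6.00 | 55 |
| south-east | 12.0 | 69 |

(standard deviation of a reading: 2 percentage points)

- ash: change nothing and wait 40 min more
- cedar: at 20 min raise the temperature by 10 K, then wait 40 min
- oak: at 20 min take out 90% of the target then present, then wait 40 min

- target that was removed still counts
- the earlier runs were read with a standard deviation of 2 percentage points
- steps thought possible: intermediate A <-> intermediate B; intermediate B -> intermediate C; starting material <-> dormant form; starting material -> target; intermediate C -> side product B; starting material <-> intermediate A; intermediate B -> side product A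

1. target, in percent of the starting material first charged, at 20 min
2. what to do for the largest gain in target; "none" if nothing gains more than 2 percentage points (ash / cedar / oak / none)
3. target present, with what was taken out counted in, in percent of the starting material first charged, after ash
4. target present, with what was taken out counted in, in percent of the starting material first charged, after cedar

I count these half-lives along the curve. At 12.0 min the south-west flask is 5.63 half-lives in, with 2.01% of the gap open, so I put the level at 73.5%. The knee at 6.00 min then reckons to 63.1%, against a reading of 65%, which lies within the scatter of 2 percentage points.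

The south-east flask, at 105 °C, crosses the same mark later, at 3.15 min, so 5.00 K of added heat shortens the half-life 1.48-fold as read.

The asked flask is the south-west flask at 20 min, which is 9.39 half-lives in. The count leaves 0.151% of the gap open, less than the 2 points an option must gain. I therefore commit to 73.5% and to none, and the readings of target do not size any slower store.

The forecast gives 73.5%, 75% after ash, 75% after cedar, and none as the choice, holding that the reservoirs “could leak back slowly and add a point or two”.

The asked flask gives 76.3% at 20 min and 78.9% after ash, and the best choice is cedar, which gains 5.6 points and reaches 81.9%.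

    intermediate A ⇌ intermediate B (K = 1.70, k = 0.110 s⁻¹, Ea = 88.0 kJ mol⁻¹, ΔH = −18.0 kJ mol⁻¹)
    intermediate B → intermediate C (k = 0.00290 s⁻¹, Ea = 117 kJ mol⁻¹)
    starting material ⇌ dormant form (K = 3.10, k = 5.40 × 10⁻⁴ s⁻¹, Ea = 116 kJ mol⁻¹, ΔH = −43.0 kJ mol⁻¹)
    starting material → target (k = 0.00460 s⁻¹, Ea = 99.0 kJ mol⁻¹)
    intermediate C → side product B (k = 0.00840 s⁻¹, Ea = 109 kJ mol⁻¹)
    starting material ⇌ intermediate A (K = 0.200, k = 0.00350 s⁻¹, Ea = 118 kJ mol⁻¹, ΔH = −61.0 kJ mol⁻¹)
    intermediate B → side product A (k = 9.80 × 10⁻⁴ s⁻¹, Ea = 123 kJ mol⁻¹)
    (constants at 110 °C)

The forecast and I part from the flask on that choice, and ash gains 2.5 points, more than the 0.151% my count leaves. At 20 min the asked flask holds 7.54% as dormant form. Carried on to 125 °C as read, the half-life shortens to 0.663 min, so a neighbour flask kept at that temperature is 30.2 half-lives in at 20 min, and it holds 86.1% target with 3.61% as dormant form.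

(The numbers in the tables were generated by integration from invented constants, and the scatter is random.)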